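Ring C of the lower flavan is disconnected across C2–C3 and C4–C4a: a cationic aryl 2-oxadiene (C2=O1–C8a=C4a, the edge of ring A) plus a two-carbon enediol. An acyclic benzotriazolyl O-aryl acetal and (Z)-1,2-bis(silyloxy)ethene should merge in one acid-catalysed operation (Mukaiyama-type addition, Friedel–Crafts closure, then loss of a temporary C4 oxygen by 1,2-hydride shift) into the flavan-3-one. The step exploits the nucleophilic C4a of phloroglucinol ring A, flanked by oxygen-bearing C5 and C8a, and the C3 oxygen, which the enediol brings. Dynamic kinetic transfer hydrogenation then sets C2 and C3. C4 oxidation gives one electrophile that serves both as precursor of the carboxymethylated lower unit and as the upper unit.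

Key step: step 3

Assumption: in step 4 the (R,R)-configured catalyst is taken to deliver hydride to the face that gives the 3R carbinol (C2 side of the ketone acting as the large, pi-rich substituent); the mirror-image catalyst is the remedy if the sense proves opposite.

Remark: flavan numbering (O1, C2, C3, C4, C4a, C5 to C8, C8a) is used throughout; "beta" means the face opposite to the C2 aryl group.

Step 1
Reactants: 1 (tert-butyldimethylsilyloxy)acetaldehyde
Product: 2 (Z)-1,2-bis(tert-butyldimethylsilyloxy)ethene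
Conditions: TBSOTf (1.1 equiv), Et3N (1.5 equiv), CH2Cl2, 0 °C to rt
Reagents that add atoms: tert-butyldimethylsilyl trifluoromethanesulfonate, CC(C)(C)[Si](C)(C)OS(=O)(=O)C(F)(F)F
Why: Soft enolisation with O-silylation (silyl enol ether formation) of the alpha-silyloxy aldehyde should give the enediol bis-silyl ether mainly as the Z isomer, whose geometry needs no control because it is erased in step 3.

Step 2
Reactants: 3 3,4-bis(benzyloxy)benzaldehyde; 4 3,5-bis(benzyloxy)phenol
Product: 6 1-{[3,5-bis(benzyloxy)phenoxy][3,4-bis(benzyloxy)phenyl]methyl}-1H-benzotriazole, via chlorobenzyl-benzotriazole 5 (not isolated)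
Conditions: 1H-benzotriazole (1.0 equiv), SOCl2 (1.2 equiv), toluene, rt, then evaporation; then 4, NaH (1.1 equiv), THF, 0 °C to rt
Reagents that add atoms: 1H-benzotriazole, c1ccc2[nH]nnc2c1
Why: In benzotriazole-mediated acetal chemistry the aldehyde condenses with benzotriazole under SOCl2 to the alpha-chloride 5, which the sodium phenoxide of 4 should substitute at oxygen by an SN1-type etherification through the benzotriazole-stabilised cation, the new acetal carbon being racemic and only transient.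

Step 3
Reactants: 6 1-{[3,5-bis(benzyloxy)phenoxy][3,4-bis(benzyloxy)phenyl]methyl}-1H-benzotriazole; 2 (Z)-1,2-bis(tert-butyldimethylsilyloxy)ethene
Product: 8 rac-5,7-bis(benzyloxy)-2-[3,4-bis(benzyloxy)phenyl]chroman-3-one, via 3,4-bis(silyloxy)flavan 7 (not isolated)
Conditions: 2 (1.1 equiv), TMSOTf (0.3 equiv), CH2Cl2 (0.02 M), −78 °C to 0 °C; aq. NaHCO3 work-up
Reagents that add atoms: none
Why: Proposed new method: Silyl triflate silylates N3 of the benzotriazole of 6 and expels it, which gives the aryl oxocarbenium ion C2=O1–C8a=C4a; the enediol ether 2 adds through an oxygen-bearing carbon (C2–C3 bond, Mukaiyama type) and the silyl-activated aldehyde carbon so formed is attacked by C4a in a 6-exo-trig Friedel–Crafts closure of ring C (C4–C4a bond), giving 7. The same acid then ionises the C4–OSi bond of 7, which is benzylic to the trioxygenated ring A, and a 1,2-hydride shift from C3 (or loss of H3 and hydrolysis of the silyl enol ether on work-up) removes the temporary C4 oxygen and leaves the C3 ketone. The closest known reaction types are the oxa-Povarov reaction of aryl oxocarbenium ions with alkenes (formal inverse-demand [4+2]) and the acid-induced conversion of flavan-3,4-diol derivatives into flavan-3-ones; their union with a silyl enediol ether is new. C2 is the only stereocentre left in 8; it forms without control and is deliberately labile (alpha to the ketone and benzylic), so that step 4 sets it. The step needs capture of the oxocarbenium ion by 2 in preference to ring A of a second molecule, which the much higher nucleophilicity of the silyl enol ether should secure, and closure at C4a, the only activated carbon within reach (the two ortho positions of ring A are equivalent); the symmetry of 2 removes any regiochemical question in the addition.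

Step 4
Reactants: 8 rac-5,7-bis(benzyloxy)-2-[3,4-bis(benzyloxy)phenyl]chroman-3-one
Product: 9 (2R,3R)-5,7-bis(benzyloxy)-2-[3,4-bis(benzyloxy)phenyl]chroman-3-ol
Conditions: RuCl[(R,R)-TsDPEN](p-cymene) (2 mol %), HCO2H/Et3N (5:2), DMF, 40 °C
Reagents that add atoms: none
Why: Noyori–Ikariya asymmetric transfer hydrogenation under dynamic kinetic resolution should work because C2 epimerises fast through the enol in the amine-buffered medium while the chiral ruthenium hydride reduces one ketone enantiomer on the face opposite to the C2 aryl group, so that the catalyst sets C3 and, through the cis preference, C2.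

Step 5
Reactants: 9 (2R,3R)-5,7-bis(benzyloxy)-2-[3,4-bis(benzyloxy)phenyl]chroman-3-ol
Product: 10 (2R,3R,4S)-5,7-bis(benzyloxy)-2-[3,4-bis(benzyloxy)phenyl]-4-(2-ethoxyethoxy)chroman-3-ol
Conditions: DDQ (2 equiv), 2-ethoxyethanol (5 equiv), CH2Cl2, rt
Reagents that add atoms: 2-ethoxyethanol, CCOCCO
Why: Oxidative benzylic C–H etherification, in which DDQ abstracts hydride from C4 (activated by the 5- and 7-benzyloxy groups of ring A) and the alcohol adds to the cation trans to the axial C3 hydroxyl, should give the 4-beta ether while the less activated C2–H and the benzyl ethers survive.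

Step 6
Reactants: 11 benzyl acetate
Product: 12 {[1-(benzyloxy)ethenyl]oxy}(tert-butyl)dimethylsilane
Conditions: LiN(i-Pr)2 (1.1 equiv), THF, −78 °C; TBSCl (1.2 equiv), DMPU, −78 °C to rt
Reagents that add atoms: tert-butyldimethylsilyl chloride, CC(C)(C)[Si](C)(C)Cl
Why: Kinetic ester enolate formation and O-silylation in the presence of DMPU should give the ketene silyl acetal without C-silylation, and no stereocentre is formed.

Step 7
Reactants: 10 (2R,3R,4S)-5,7-bis(benzyloxy)-2-[3,4-bis(benzyloxy)phenyl]-4-(2-ethoxyethoxy)chroman-3-ol; 12 {[1-(benzyloxy)ethenyl]oxy}(tert-butyl)dimethylsilane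
Product: 13 benzyl 2-{(2R,3R,4S)-5,7-bis(benzyloxy)-2-[3,4-bis(benzyloxy)phenyl]-3-hydroxychroman-4-yl}acetate
Conditions: 12 (3 equiv), TMSOTf (0.2 equiv), CH2Cl2, −78 °C
Reagents that add atoms: none
Why: In a Mukaiyama-type SN1 alkylation the silyl triflate ionises the C4 ether to the ring-A-stabilised benzylic cation and the ketene silyl acetal should attack it on the beta face, anti to the axial C3 hydroxyl of the 2,3-cis ring, so that the 3,4-trans (4S) centre is set by substrate control.

Step 8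
Reactants: 13 benzyl 2-{(2R,3R,4S)-5,7-bis(benzyloxy)-2-[3,4-bis(benzyloxy)phenyl]-3-hydroxychroman-4-yl}acetate; 10 (2R,3R,4S)-5,7-bis(benzyloxy)-2-[3,4-bis(benzyloxy)phenyl]-4-(2-ethoxyethoxy)chroman-3-ol
Product: 14 benzyl 2-{(2R,3R,4S)-5,7-bis(benzyloxy)-2-[3,4-bis(benzyloxy)phenyl]-8-{(2R,3R,4R)-5,7-bis(benzyloxy)-2-[3,4-bis(benzyloxy)phenyl]-3-hydroxychroman-4-yl}-3-hydroxychroman-4-yl}acetate
Conditions: 13 (3 equiv, excess recovered), 10 (1 equiv), TMSOTf (0.2 equiv), CH2Cl2, −78 °C
Reagents that add atoms: none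
Why: In this Friedel–Crafts-type interflavan coupling the C4 cation from 10 should be captured by C8 of 13, the most nucleophilic free position of its ring A, again anti to the C3 hydroxyl (4-beta to 8 bond, 4R), while the excess of 13 suppresses self-condensation of 10.

Step 9
Reactants: 14 benzyl 2-{(2R,3R,4S)-5,7-bis(benzyloxy)-2-[3,4-bis(benzyloxy)phenyl]-8-{(2R,3R,4R)-5,7-bis(benzyloxy)-2-[3,4-bis(benzyloxy)phenyl]-3-hydroxychroman-4-yl}-3-hydroxychroman-4-yl}acetate
Product: 15 2-{(2R,3R,4S)-2-(3,4-dihydroxyphenyl)-8-[(2R,3R,4R)-2-(3,4-dihydroxyphenyl)-3,5,7-trihydroxychroman-4-yl]-3,5,7-trihydroxychroman-4-yl}acetic acid (CNP0190976.1)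
Conditions: H2 (1 atm), Pd(OH)2/C (20 wt %), THF/MeOH/H2O (20:20:1), rt
Reagents that add atoms: none
Why: Catalytic hydrogenolysis over Pd(OH)2/C should cleave the eight benzyl ethers and the benzyl ester in one neutral operation that leaves the acid-labile interflavan bond and every stereocentre untouched.

Compound list

1 | (tert-butyldimethylsilyloxy)acetaldehyde | O=CCO[Si](C)(C)C(C)(C)C | starting material
2 | (Z)-1,2-bis(tert-butyldimethylsilyloxy)ethene | CC(C)(C)[Si](C)(C)O/C=C\O[Si](C)(C)C(C)(C)C | intermediate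
3 | 3,4-bis(benzyloxy)benzaldehyde | O=Cc1ccc(OCc2ccccc2)c(OCc2ccccc2)c1 | starting material
4 | 3,5-bis(benzyloxy)phenol | Oc1cc(OCc2ccccc2)cc(OCc2ccccc2)c1 | starting material
5 | 1-{chloro[3,4-bis(benzyloxy)phenyl]methyl}-1H-benzotriazole (racemic, not isolated) | ClC(c1ccc(OCc2ccccc2)c(OCc2ccccc2)c1)n1nnc2ccccc21 | intermediate
6 | 1-{[3,5-bis(benzyloxy)phenoxy][3,4-bis(benzyloxy)phenyl]methyl}-1H-benzotriazole (racemic) | C(Oc1cc(OCc2ccccc2)cc(OCc2ccccc2)c1)(c1ccc(OCc2ccccc2)c(OCc2ccccc2)c1)n1nnc2ccccc21 | intermediate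
7 | 5,7-bis(benzyloxy)-2-[3,4-bis(benzyloxy)phenyl]-3,4-bis(tert-butyldimethylsilyloxy)chroman (racemic mixture of diastereomers, not isolated) | CC(C)(C)[Si](C)(C)OC1C(O[Si](C)(C)C(C)(C)C)c2c(OCc3ccccc3)cc(OCc3ccccc3)cc2OC1c1ccc(OCc2ccccc2)c(OCc2ccccc2)c1 | intermediate
8 | rac-5,7-bis(benzyloxy)-2-[3,4-bis(benzyloxy)phenyl]chroman-3-one | O=C1Cc2c(OCc3ccccc3)cc(OCc3ccccc3)cc2OC1c1ccc(OCc2ccccc2)c(OCc2ccccc2)c1 | intermediate
9 | (2R,3R)-5,7-bis(benzyloxy)-2-[3,4-bis(benzyloxy)phenyl]chroman-3-ol | C1c2c(OCc3ccccc3)cc(OCc3ccccc3)cc2O[C@H](c2ccc(OCc3ccccc3)c(OCc3ccccc3)c2)[C@@H]1O | intermediate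
10 | (2R,3R,4S)-5,7-bis(benzyloxy)-2-[3,4-bis(benzyloxy)phenyl]-4-(2-ethoxyethoxy)chroman-3-ol | CCOCCO[C@H]1c2c(OCc3ccccc3)cc(OCc3ccccc3)cc2O[C@H](c2ccc(OCc3ccccc3)c(OCc3ccccc3)c2)[C@@H]1O | intermediate
11 | benzyl acetate | CC(=O)OCc1ccccc1 | starting material
12 | {[1-(benzyloxy)ethenyl]oxy}(tert-butyl)dimethylsilane | C=C(OCc1ccccc1)O[Si](C)(C)C(C)(C)C | intermediate
13 | benzyl 2-{(2R,3R,4S)-5,7-bis(benzyloxy)-2-[3,4-bis(benzyloxy)phenyl]-3-hydroxychroman-4-yl}acetate | O=C(OCc1ccccc1)C[C@H]1c2c(OCc3ccccc3)cc(OCc3ccccc3)cc2O[C@H](c2ccc(OCc3ccccc3)c(OCc3ccccc3)c2)[C@@H]1O | intermediate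
14 | benzyl 2-{(2R,3R,4S)-5,7-bis(benzyloxy)-2-[3,4-bis(benzyloxy)phenyl]-8-{(2R,3R,4R)-5,7-bis(benzyloxy)-2-[3,4-bis(benzyloxy)phenyl]-3-hydroxychroman-4-yl}-3-hydroxychroman-4-yl}acetate | O=C(OCc1ccccc1)C[C@H]1c2c(OCc3ccccc3)cc(OCc3ccccc3)c([C@H]3c4c(OCc5ccccc5)cc(OCc5ccccc5)cc4O[C@H](c4ccc(OCc5ccccc5)c(OCc5ccccc5)c4)[C@@H]3O)c2O[C@H](c2ccc(OCc3ccccc3)c(OCc3ccccc3)c2)[C@@H]1O | intermediate
15 | 2-{(2R,3R,4S)-2-(3,4-dihydroxyphenyl)-8-[(2R,3R,4R)-2-(3,4-dihydroxyphenyl)-3,5,7-trihydroxychroman-4-yl]-3,5,7-trihydroxychroman-4-yl}acetic acid (CNP0190976.1) | O=C(O)C[C@H]1c2c(O)cc(O)c([C@H]3c4c(O)cc(O)cc4O[C@H](c4ccc(O)c(O)c4)[C@@H]3O)c2O[C@H](c2ccc(O)c(O)c2)[C@@H]1O | target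

Total step count: 9.
Longest linear sequence: 7 steps (steps 2, 3, 4, 5, 7, 8, 9); steps 1 and 6 are one-step side branches.

Steps most likely to fail

1. Step 3 (bears the label). The cations may leave the intended path: the oxocarbenium ion may be captured by ring A of a second molecule, or the late C4 cation may be intercepted intermolecularly before the hydride shift, which would give oligomers. The fallback sets out from 6 and comes back at 8. Compound 6 and 2 are combined with ZnBr2 in CH2Cl2 at −40 °C, a known Lewis-acid substitution of benzotriazolyl ethers by silyl enol ethers, and quenched cold to isolate 3-[3,5-bis(benzyloxy)phenoxy]-3-[3,4-bis(benzyloxy)phenyl]-2-(tert-butyldimethylsilyloxy)propanal F1. F1 is then cyclised on its own at high dilution with camphorsulfonic acid in toluene (Friedel–Crafts hydroxyalkylation, then acid-induced loss of the C4 hydroxyl with hydride shift and desilylation), which should give 8.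

2. Step 4. Epimerisation at C2 may be slow relative to reduction, or facial discrimination may be weak for a ketone that carries no aryl group directly on the carbonyl; either would erode enantiomeric purity and the cis preference. The fallback sets out from 8 and comes back at 9. Reduction of 8 with LiBH(s-Bu)3 and LiBr in THF at −78 °C, a known cis-selective reduction of this ketone class, should give racemic cis-5,7-bis(benzyloxy)-2-[3,4-bis(benzyloxy)phenyl]chroman-3-ol F2. Esterification with (S)-2-methoxy-2-phenylacetic acid (DCC, DMAP, CH2Cl2) gives two diastereomeric esters that are separated by chromatography: the (2R,3R)-chromanyl (S)-2-methoxy-2-phenylacetate F3 and the (2S,3S)-chromanyl (S)-2-methoxy-2-phenylacetate F4. Methanolysis of F3 (K2CO3, MeOH/THF) returns 9.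

3. Step 8. The electrophile may condense with itself through its own C8, and the nucleophile may react at C6, so that oligomers and regioisomers form. The fallback sets out from 9 and comes back at 15. Bromination of 9 with N-bromosuccinimide in CH2Cl2 should give (2R,3R)-5,7-bis(benzyloxy)-2-[3,4-bis(benzyloxy)phenyl]-8-bromochroman-3-ol F5. DDQ and 2-ethoxyethanol as in step 5 give (2R,3R,4S)-5,7-bis(benzyloxy)-2-[3,4-bis(benzyloxy)phenyl]-8-bromo-4-(2-ethoxyethoxy)chroman-3-ol F6, which can no longer act as a nucleophile at C8. Coupling of F6 with 13 (1.5 equiv) under TMSOTf gives the 8-bromo analogue of 14 (bromine on C8 of the upper unit) F7. Hydrogenolysis of F7 over Pd(OH)2/C with Et3N removes the bromine together with the benzyl groups and gives 15.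

Further compounds

F1 | step 3 | 3-[3,5-bis(benzyloxy)phenoxy]-3-[3,4-bis(benzyloxy)phenyl]-2-(tert-butyldimethylsilyloxy)propanal (racemic mixture of diastereomers) | O=CC(O[Si](C)(C)C(C)(C)C)C(Oc1cc(OCc2ccccc2)cc(OCc2ccccc2)c1)c1ccc(OCc2ccccc2)c(OCc2ccccc2)c1
F2 | step 4 | racemic cis-5,7-bis(benzyloxy)-2-[3,4-bis(benzyloxy)phenyl]chroman-3-ol (both enantiomers written) | C1c2c(OCc3ccccc3)cc(OCc3ccccc3)cc2O[C@H](c2ccc(OCc3ccccc3)c(OCc3ccccc3)c2)[C@@H]1O.C1c2c(OCc3ccccc3)cc(OCc3ccccc3)cc2O[C@@H](c2ccc(OCc3ccccc3)c(OCc3ccccc3)c2)[C@H]1O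
F3 | step 4 | (2R,3R)-5,7-bis(benzyloxy)-2-[3,4-bis(benzyloxy)phenyl]chroman-3-yl (S)-2-methoxy-2-phenylacetate | C1c2c(OCc3ccccc3)cc(OCc3ccccc3)cc2O[C@H](c2ccc(OCc3ccccc3)c(OCc3ccccc3)c2)[C@@H]1OC(=O)[C@@H](OC)c1ccccc1
F4 | step 4 | (2S,3S)-5,7-bis(benzyloxy)-2-[3,4-bis(benzyloxy)phenyl]chroman-3-yl (S)-2-methoxy-2-phenylacetate | C1c2c(OCc3ccccc3)cc(OCc3ccccc3)cc2O[C@@H](c2ccc(OCc3ccccc3)c(OCc3ccccc3)c2)[C@H]1OC(=O)[C@@H](OC)c1ccccc1
F5 | step 8 | (2R,3R)-5,7-bis(benzyloxy)-2-[3,4-bis(benzyloxy)phenyl]-8-bromochroman-3-ol | C1c2c(OCc3ccccc3)cc(OCc3ccccc3)c(Br)c2O[C@H](c2ccc(OCc3ccccc3)c(OCc3ccccc3)c2)[C@@H]1O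
F6 | step 8 | (2R,3R,4S)-5,7-bis(benzyloxy)-2-[3,4-bis(benzyloxy)phenyl]-8-bromo-4-(2-ethoxyethoxy)chroman-3-ol | CCOCCO[C@H]1c2c(OCc3ccccc3)cc(OCc3ccccc3)c(Br)c2O[C@H](c2ccc(OCc3ccccc3)c(OCc3ccccc3)c2)[C@@H]1O
F7 | step 8 | benzyl 2-{(2R,3R,4S)-5,7-bis(benzyloxy)-2-[3,4-bis(benzyloxy)phenyl]-8-{(2R,3R,4S)-5,7-bis(benzyloxy)-2-[3,4-bis(benzyloxy)phenyl]-8-bromo-3-hydroxychroman-4-yl}-3-hydroxychroman-4-yl}acetate | O=C(OCc1ccccc1)C[C@H]1c2c(OCc3ccccc3)cc(OCc3ccccc3)c([C@H]3c4c(OCc5ccccc5)cc(OCc5ccccc5)c(Br)c4O[C@H](c4ccc(OCc5ccccc5)c(OCc5ccccc5)c4)[C@@H]3O)c2O[C@H](c2ccc(OCc3ccccc3)c(OCc3ccccc3)c2)[C@@H]1O
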